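Its constants were chosen freely; the result is computed.

Per molar per second is the unit of the two constants that matter here, and since both multiply the same reagent, their ratio has no unit at all. I had to compare the following set-ups of one charge.

| flask | starting material | reagent | remark | time |
|---|---|---|---|---|
| dusk | 28 mM | 1.30 equiv | one stirred flow tank at steady state, fed with the mixture as stated, mean residence time 8.0 h |  |
| spring | 28 mM | 1.30 equiv (fed, over 8.00 h) | a stirred flask in which reagent is dosed at a steady rate over 8.00 h without added volume, worked up at 8.0 h | 8.0 h |
| noon | 28 mM (fed, over 8.00 h) | 1.30 equiv | all but starting material at the start; starting material goes in evenly over 8.00 h, the run ends at 8.0 h | 8.0 h |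
| midnight | 28 mM | 1.30 equiv | a closed flask charged with all of it at once and left for 8.0 h | 8.0 h |

    starting material + reagent → single product + by-product (k1 = 0.0037 M⁻¹ s⁻¹)
    reagent + single product → bis adduct + by-product (k2 = 0.0024 M⁻¹ s⁻¹)
    reagent + bis adduct → triple product + by-product (k3 = 4.2 × 10⁻⁴ M⁻¹ s⁻¹)
    reagent + triple product → tetra adduct + by-product (k4 = 0.0046 M⁻¹ s⁻¹)
    reagent ⇌ dormant form (K5 = 0.64, k5 = 3.4 × 10⁻⁵ s⁻¹)
    reagent → decomposition product (k6 = 3.4 × 10⁻⁷ s⁻¹)
    starting material + by-product → side product (k7 = 0.0065 M⁻¹ s⁻¹)

- the stated concentrations are those of everything mixed, before any reaction; amounts are the same in each set-up
- the feed brings no volume worth counting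
- run time (spring): 8.0 h

- the set-up with the highest amount of single product at the outlet or at the end, in percent of the starting material put in ("none" if the first two lie within 2 percentage points) (dusk / spring / noon / midnight / none)
- amount of single product at the outlet or at the end, in percent of the starting material put in, dusk
- amount of single product at the outlet or at the end, in percent of the starting material put in, spring
- amount of single product at the outlet or at the end, in percent of the starting material put in, noon
- amount of single product at the outlet or at the end, in percent of the starting material put in, midnight

I wrote a and m for the fractions of the charged starting material present as starting material and as single product, B for free reagent, and k and k′ for the constants of the first and second steps. With the first step by itself, the closed flask midnight integrated to a = 13.7% at 8.0 h, so my hand figure for m there was 86.3%.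

Then I added the second step, which made dm/dt = B(ka − k′m) against da/dt = −kBa. Dividing one by the other removed B and time, and the integral, with r = k/k′, was m = r(a^(1/r) − a)/(r − 1). Its crest lay where m/a reached the critical ratio r, the selectivity factor of the pair, 1.54, and its height was 45.0%. B stands in front of both terms of dm/dt, so in midnight, spring and noon alike m rises below r and falls above it.

Last came the rest. The by-product attacks starting material without making single product, and its share of that loss reaches 63.7% once by-product equals reagent. I charged half of this share against the crest and committed to 30.6% as the crest of midnight. The third and fourth steps start beyond single product, and the dormant form acts on B, so the ratio r stood unchanged while the height did not. Decomposition, with a half-life of 24 d against 8.0 h, I dropped. Dusk has an outflow, so this reckoning gave me no figure for it.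

The forecast gave 20% for dusk, 33% for spring, 26% for noon and 28% for midnight, and named spring as best, holding that “Dosing the reagent keeps the single product from being over-reacted”. My 30.6% lies above its midnight figure, though mine was a crest and not a reading at the end.

The simulation gave 19.7% for dusk, 33.0% for spring, 26.2% for noon and 30.1% for midnight, so spring led, and the forecast stood within tolerance throughout. Midnight had held 35.8% at 4.00 h, more than spring held at its end. Its m/a was then 2.20, above r, so that flask was already past its crest, while spring ended at 1.64, close to r.

For midnight left until 5.0 h, the rate at 4.00 h written with r gave a fall of 0.966% of the charge, hence about 34.8%. The computed flask held 34.5%.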